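A small charge of enzyme, 1.2 µM in the green run, holds substrate near 42.5 % from the first reading on, while the violet run with 1.9 µM ends lower, at 27.1 %. So plateau height follows the enzyme charge, and the readings point to a contest of two times.

| flask | substrate | enzyme | remark | time |
|---|---|---|---|---|
| green | 5 mM | 1.2 µM | run made earlier |  |
| violet | 5 mM | 1.9 µM | run made earlier |  |
| red | 10 mM | 2.5 µM | run made earlier |  |
| flask | 5.0 mM | 2.5 µM |  | 12 min |

| run | time / min | target / % | isomer of the product / % | substrate / % |
|---|---|---|---|---|
| green | 2.50 | 49.7 | 7.4 | 42.4 |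
| green | 5.00 | 50.6 | 7.5 | 42.4 |
| green | 8.00 | 50.4 | 7.1 | 41.8 |
| green | 10.0 | 49.5 | 7.7 | 42.5 |
| violet | 0.833 | 54.8 | 9.8 | 35.5 |
| violet | 2.00 | 58.2 | 12.3 | 27.7 |
| violet | 4.00 | 59.8 | 13.2 | 28.1 |
| violet | 10.0 | 59.8 | 12.7 | 27.1 |
| red | 1.33 | 54.8 | 12.7 | 33.5 |
| red | 3.00 | 55.1 | 14.4 | 31.3 |
| red | 6.00 | 54.2 | 14.7 | 30.7 |
| red | 10.0 | 56.1 | 14.4 | 30.6 |

(scatter of a reading: 0.5 percentage points)

1. target at 12 min, in percent of the substrate charged
2. isomer of the product at 12 min, in percent of the substrate charged



Call depth the natural logarithm of charged over remaining substrate. The first time is the life of the enzyme. In the violet run at 0.833 min, a share 20.7 % of the final depth was still to come, which reads as a life of 0.529 min. The second is the substrate time, in which working enzyme lowers substrate by a factor e; it shortens with enzyme charge. Final depth is life over substrate time.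

The violet run gives the capacity, depth per micromolar of enzyme, 0.687 µM⁻¹. For the flask with 2.5 µM, the substrate time is 0.308 min and the depth 1.72. The life is short against 12 min, so the plateau stands by then.

The green run reads a capacity of 0.713 µM⁻¹, higher than the violet one, and each reading behind these carries a scatter of 0.5 percentage points. Putting the first depth back on the line through both runs gives capacity 0.663 µM⁻¹, depth 1.66, and 19.0 % substrate left by this reckoning.

The forecast says “conversion stops once its finite catalytic capacity is spent” and gives 65 % target (60 % to 70 %) and 18 % isomer of the product (15 % to 23 %). Those two sum to 83.0 %, more than the 81.0 % consumed in the reckoning above.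

The flask gives 63.8 % target and 17.0 % isomer of the product.

    enzyme → spent catalyst (k = 0.0310 s⁻¹)
    substrate + enzyme → target + enzyme, rate k2*[substrate]*[enzyme]/(1 + ([substrate]/Km2) + ([target]/Kp2)) (11.0 mM, 3.00 mM, k = 40000 M⁻¹ s⁻¹)
    target + enzyme ⇌ isomer of the product + enzyme, rate k3*[enzyme]*[target] forward; the back reaction follows from the equilibrium constant (K = 0.450, k = 7500 M⁻¹ s⁻¹)

The enzyme half-life, 0.37 min, is short against 12 min. At 6.00 min the conversion of substrate into target has >99.9 % of its turnover behind it, and the flask holds 19 % substrate at 12.0 min, a depth of 1.66. A neighbour flask with 0.620 µM of enzyme, at capacity 0.687 µM⁻¹, is reckoned to keep 65.3 % substrate, and it keeps 62 %.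

The readings are calculated with constants of no real substance, noise included.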